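## The problem

The target (38) is built from two bicyclic halves joined by the C4–C5 ethano link between C6 and the enone β-carbon C3. Atom numbers follow the heavy-atom order of the target SMILES. The AB half is a trans-fused perhydro-1-benzoxepine (ring A: O16, C17, C7, C9, C10, C11, C13; ring B: C6, C7, C17, C18, C19, C20). The CD half is a cis-fused octalone (ring C: C2, C3, C23, C24, C25, C26; ring D: C23, C24, C28, C31, C32, C33).

Five stereocentres lie in the AB half (C6, C7, C11, C17, C20) and three in the CD half (C23, C24, C28). The two-carbon link insulates them, so each half needs its own source of absolute configuration and the halves are best joined late.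

In the AB half the quaternary C7 is the control element. Once ring A is trans-fused its methyl C8 is axial and shields the upper face of C6, C20 and of a C10=C11 alkene. The C7/C17 relation (O16 cis to C8, trans to C9) must therefore be made first. Hydride reduction of a 2-allyl-2-methyl-1,3-diketone is expected to deliver hydride anti to the larger allyl group and place the hydroxyl cis to allyl, which is the wrong relation; it is not relied on here.

In the CD half the C28 carbinol can direct C24. The cis ring fusion at C23 lies α to a carbonyl in every practical precursor and is probably not the more stable arrangement, so it must be set kinetically and kept away from base.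

Groups that will not survive rough treatment are the tertiary carbinols C20 and C28 (elimination in acid), β-hydroxy ketone intermediates (retro-aldol), the enone with its γ-hydrogen at C23, and the hindered tertiary ether O16–C13, which is hard to form by cyclisation.

The feature that opens the key step: in ring A the fully substituted C13 sits between O16 and the carbinol C11. An allyl group on C7 and a 1,1-dimethylallyl ether on O16 therefore map onto a C10=C11 alkene, which closes ring A by metathesis and later carries O12 in by epoxidation and hydride opening at C10.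

## Retrosynthesis

**Endgame, cut C3–C4.** Target 38 comes from its tris(triethylsilyl) ether 37, and 37 from the tertiary allylic alcohol 36 by oxidative 1,3-transposition. Cutting C3–C4 in 36 gives the alkyl iodide 21 (AB half) and the bicyclic enone 34 (CD half). This cut is preferred to C4–C5 or C5–C6 because it leaves C6 with a plain two-carbon chain and uses the enone carbonyl as the only activating group. A vinylogous-ester partner would need regioselective enol etherification of an unsymmetrical 1,3-dione; enone 34 avoids that. The forward reaction asks for 1,2-addition of a primary alkyllithium to a hindered enone without enolisation at C23.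

**CD half, ring C.** Enone 34 is opened at C2=C26 to keto aldehyde 33 (intramolecular aldol condensation). 33 comes from alkene 32 by ozonolysis, and 32 from the cyclohexenyl ketone 30 by conjugate allylation (C24–C25) with kinetic protonation at C23. Ketone 30 is reached through Weinreb amide 29 and enol triflate 28 from ketone 27, the silyl ether of 26. The C28 silyloxy group is the only stereocentre in 30; it must steer the allyl group to the opposite face, and protonation must then give the cis relation.

**CD half, C28.** β-Hydroxy ketone 26 comes from epoxy ketone 25 by reductive cleavage of the Cα–O bond, and 25 by catalytic asymmetric epoxidation of enone 24. Enone 24 is two steps from commercial 22 via 23. This places all absolute stereocontrol of the CD half in one catalytic step on a simple enone.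

**AB half, functional groups.** Iodide 21 comes from alcohol 20, the selectively unmasked form of tris-silyl ether 19, which is made from triol 18. Triol 18 arises from epoxy diol 17 by hydride opening of the oxirane at C10, which leaves O12 on C11.

**AB half, C6 and C20.** Epoxy diol 17 is cut at C6–H and C20–O22 back to diene 15: a cyclic hydroboration in which boron, tethered through C4–C5, adds to C20 and hydrogen to C6 from the face opposite C8. This sets both centres in one step, and the trans-diequatorial relation of C5 and O22 falls out of the syn addition. Diene 15 comes from enol triflate 14, ketone 13 and ketone 12 by methylation, triflation and vinylation. Borane chemistry demands that no other alkene be present, which fixes the timing of the key step.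

**Key disconnection, C10=C11.** Oxirane 12 comes from oxepene 11, and 11 from diene 10 by ring-closing metathesis. Closing ring A at C10=C11 is preferred to closing O16–C13 (a hindered tertiary ether by cyclisation) or C9–C10 (no handle for O12). Running it on ketone 10, before ring B is elaborated, removes the allyl group before hydroboration and gives a rigid bicycle for the later face-selective steps. The oxirane then serves as the protected form of both the alkene and O12.

**Start of the AB half.** Diene 10 comes from hydroxy ketone 7 and imidate 9 (from alcohol 8). Hydroxy ketone 7 is cut at C7–C9 to epoxy ketone 4 and allyl bromide 5: reductive cleavage gives a regiospecific enolate that is allylated anti to the C17 alkoxide, which is exactly the O16-trans-to-C9 relation needed. Epoxy ketone 4 comes from epoxy alcohol 3, allylic alcohol 2 and enone 1 by CBS reduction, hydroxyl-directed epoxidation and oxidation.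

## Roads not taken

**Alternative 1:** The cut is C24–C28, with ring C taken from an arene. In the forward step SmI2 with HMPA reduces the methyl ketone of aryl ketone A1 (a 2,6-dimethoxytoluene carrying the tertiary alkyl chain on C23) to a ketyl that adds to C24, giving dienol A2.
- Merits: very short; ring D and the C28 carbinol form together; both ring C oxygens arrive as enol ethers, so hydrolysis leads straight to a vinylogous ester.
- Weak points: an electron-rich, unactivated dimethoxyarene is a poor ketyl acceptor, so simple reduction or pinacol coupling competes. A1 is achiral, so the absolute configuration needs an external chiral agent for which there is little basis. C23 is set only on hydrolysis, under thermodynamic control.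
- Comparison: A2 would be reached in far fewer steps than the eleven used here for the CD half (steps 17–27), and in that respect this road is better. The chosen plan sets against it catalytic control of C28 on a simple enone and C28-directed formation of C24.

**Alternative 2:** The cut is C23–C24 and C25–C26. Triene A3 undergoes an intramolecular Diels–Alder reaction under a chiral oxazaborolidinium acid to give the cis-fused ketone A4.
- Merits: both ring-fusion centres are formed cis in one catalytic enantioselective step. This is better than the conjugate addition and protonation pair used here (step 25), which is the weakest part of the CD half.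
- Weak points: C28 is still a ketone in A4. In the cis-fused ketone the C3 arm is axial over the face from which methyl must arrive to leave O30 cis to H24, so methyl addition is likely to give the wrong epimer. The C26 oxygen is missing and needs a later enone transposition. The 2-silyloxydiene must survive a strong Lewis acid.
- Comparison: the chosen plan sets against the better ring fusion an early, catalyst-controlled C28 and a C24 that is not epimerisable once formed.

**Alternative 3:** The cut is C20–C6 in ring B. SmI2 reduces the C20 methyl ketone of oxepane A5 to a ketyl that adds to C6 of the enoate, and O22 lactonises onto C4 to give A6.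
- Merits: ring B, C6 and C20 in one step, with the anti relation of O22 and C5 that ketyl–enoate cyclisations usually give. This is better step economy than steps 9–12 here.
- Weak points: A5 must already carry the quaternary C7, C17 and C11 on a flexible seven-membered ring, without ring B to control them, and the hindered O16–C13 ether must be made first. The new bond forms next to the quaternary C7. The lactone must still be reduced and C4 activated.
- Comparison: the chosen plan sets against it a cheap enantioselective entry, a rigid trans-fused bicycle that directs C6, C20 and C11, and ring closure by a carbon–carbon event.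

Key step: step 7

## Route

Assumptions:
- Compounds 1, 5, 8 and 22 are purchased.
- Compound 13 is carried as a mixture at C20 and compound 36 as a mixture at C3; both centres become sp2 later.
- In step 19 the quinine-derived amine salt is taken to give (1S,6S)-25; if the sense is the reverse, the quinidine-derived pseudo-enantiomer is used.

### AB half

Step 1
Reactants: 1 2-methylcyclohex-2-en-1-one
Product: 2 (R)-2-methylcyclohex-2-en-1-ol
Conditions: (S)-2-methyl-CBS-oxazaborolidine (10 mol %), catecholborane, toluene, −78 °C
Reagents that add atoms: none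
Why: Corey–Bakshi–Shibata reduction; the alkene arm acts as the large group, so the (S)-catalyst should give the (R)-carbinol, which later relays its configuration to C7 and C17.

Step 2
Reactants: 2 (R)-2-methylcyclohex-2-en-1-ol
Product: 3 (1R,2R,6S)-1-methyl-7-oxabicyclo[4.1.0]heptan-2-ol (oxirane cis to OH)
Conditions: VO(acac)2 (2 mol %), t-BuOOH, CH2Cl2, 0 °C
Reagents that add atoms: tert-butyl hydroperoxide, CC(C)(C)OO
Why: Hydroxyl-directed epoxidation of a cyclic allylic alcohol; oxygen is delivered from the face of the vanadium-bound hydroxyl, setting the future C17–O bond.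

Step 3
Reactants: 3 (1R,2R,6S)-1-methyl-7-oxabicyclo[4.1.0]heptan-2-ol
Product: 4 (1S,6S)-1-methyl-7-oxabicyclo[4.1.0]heptan-2-one
Conditions: Dess–Martin periodinane, NaHCO3, CH2Cl2, rt
Reagents that add atoms: none
Why: Buffered periodinane oxidation of a secondary alcohol leaves the oxirane untouched; the carbinol centre has done its work as relay.

Step 4
Reactants: 4 (1S,6S)-1-methyl-7-oxabicyclo[4.1.0]heptan-2-one; 5 allyl bromide
Product: 7 (2R,3S)-3-hydroxy-2-methyl-2-(prop-2-en-1-yl)cyclohexan-1-one, via dilithium alkoxide enolate 6 (not isolated)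
Conditions: Li (2.2 equiv), NH3/THF, −78 °C; isoprene; then 5, −78 to −45 °C; NH4Cl at −78 °C
Reagents that add atoms: none
Why: Reductive alkylation of an α,β-epoxy ketone: two-electron cleavage of the C7–O bond gives the regiospecific C6=C7 enolate with the C17 alkoxide intact. The alkoxide is held pseudo-axial by A(1,2) strain with C8, so allyl bromide should enter anti to it (as in a Fráter–Seebach alkylation), setting C7 with O16 trans to C9; the cold quench guards against retro-aldol.

Step 5
Reactants: 8 2-methylbut-3-en-2-ol
Product: 9 2-methylbut-3-en-2-yl 2,2,2-trichloroacetimidate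
Conditions: Cl3CCN, DBU (10 mol %), CH2Cl2, 0 °C
Reagents that add atoms: trichloroacetonitrile, ClC(Cl)(Cl)C#N
Why: Base-catalysed addition of an alcohol to trichloroacetonitrile; routine for tertiary alcohols.

Step 6
Reactants: 7 (2R,3S)-3-hydroxy-2-methyl-2-(prop-2-en-1-yl)cyclohexan-1-one; 9 2-methylbut-3-en-2-yl 2,2,2-trichloroacetimidate
Product: 10 (2R,3S)-2-methyl-3-[(2-methylbut-3-en-2-yl)oxy]-2-(prop-2-en-1-yl)cyclohexan-1-one
Conditions: CF3SO3H (5 mol %), cyclohexane/CH2Cl2, −20 to 0 °C
Reagents that add atoms: none
Why: Acid-catalysed tert-alkylation of an alcohol by a trichloroacetimidate; the O16–C13 bond is made intermolecularly at the tertiary terminus of the ion pair under kinetic control, and the C17–O bond is not broken.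

Step 7
Reactants: 10 (2R,3S)-2-methyl-3-[(2-methylbut-3-en-2-yl)oxy]-2-(prop-2-en-1-yl)cyclohexan-1-one
Product: 11 (5aR,9aS)-2,2,5a-trimethyl-5,5a,7,8,9,9a-hexahydro-1-benzoxepin-6(2H)-one (trans-fused oxepene, C10=C11)
Conditions: RuCl2(H2IMes)(PCy3)(=CHPh) (second-generation Grubbs catalyst, 5 mol %), CH2Cl2, 0.005 M, 40 °C
Reagents that add atoms: none
Why: Ring-closing alkene metathesis: the ruthenium carbene initiates at the unhindered allyl terminus (C10), forms a metallacyclobutane with the 1,1-dimethylallyl alkene and releases ethene, giving the C10=C11 bond. The closest known reaction type is ring-closing metathesis to 2,2-disubstituted dihydrooxepines and oxepenes whose allylic ether carbon is fully substituted. Ring A closes as a seven-membered ring by formation of an endocyclic alkene, which the ring size forces to be cis. No stereocentre is formed, and C7 and C17 are not touched. The step needs cyclisation to win over oligomerisation: in the chair of 10 with C8 axial, C9 and O16 are trans-diequatorial and gauche, the gem-dimethyl group on C13 further favours the folded ether, and high dilution does the rest. The ketone is inert to the catalyst, and the hindered O16–C13 bond already exists, so the closure is a carbon–carbon event.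

Step 8
Reactants: 11 (5aR,9aS)-2,2,5a-trimethyl-5,5a,7,8,9,9a-hexahydro-1-benzoxepin-6(2H)-one
Product: 12 (3S,4S,5aR,9aS)-3,4-epoxy-2,2,5a-trimethyloctahydro-1-benzoxepin-6(2H)-one (oxirane on C10–C11, anti to C8)
Conditions: mCPBA, NaHCO3, CH2Cl2, 0 °C
Reagents that add atoms: 3-chloroperbenzoic acid, O=C(OO)c1cccc(Cl)c1
Why: Prilezhaev epoxidation; the axial C8 methyl on C7 projects over the upper face of the C9–C10 region, so the peracid should attack from below and set C11 (and C10), while the hindered ketone resists Baeyer–Villiger oxidation under buffered cold conditions.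

Step 9
Reactants: 12 (3S,4S,5aR,9aS)-3,4-epoxy-2,2,5a-trimethyloctahydro-1-benzoxepin-6(2H)-one
Product: 13 the C20-methyl ketone of 12 (2,2,5a,7-tetramethyl analogue, C20 epimers)
Conditions: LiN(iPr)2, THF, −78 °C; MeI, −78 to −20 °C
Reagents that add atoms: iodomethane, CI
Why: Enolate alkylation; C20 is the only enolisable position because C7 is quaternary, and the oxirane is inert to amide base at low temperature.

Step 10
Reactants: 13 the C20-methyl ketone of 12
Product: 14 C6 enol triflate of 13 (C6=C20 tetrasubstituted)
Conditions: KN(SiMe3)2, THF, −78 to 0 °C; PhNTf2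
Reagents that add atoms: N-phenylbis(trifluoromethanesulfonimide), O=S(=O)(N(c1ccccc1)S(=O)(=O)C(F)(F)F)C(F)(F)F
Why: O-Triflation of the single possible enolate; the C20 stereocentre is erased.

Step 11
Reactants: 14 C6 enol triflate of 13
Product: 15 C6-vinyl diene (C4=C5–C6=C20) with the C10–C11 oxirane
Conditions: CH2=CHBF3K, PdCl2(dppf) (5 mol %), Cs2CO3, THF/H2O, 70 °C
Reagents that add atoms: potassium vinyltrifluoroborate, C=C[B-](F)(F)F.[K+]
Why: Suzuki–Miyaura coupling of an enol triflate brings in C5 and C4; the mildly basic aqueous medium spares the oxirane.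

Step 12
Reactants: 15 C6-vinyl diene with the C10–C11 oxirane
Product: 17 epoxy diol (C4–OH, C20–OH; H6 and O22 on the face opposite C8), via borolane 16 (not isolated)
Conditions: BH3·THF (1.1 equiv), THF, 0 °C to rt; then NaOH, H2O2, 0 °C
Reagents that add atoms: hydrogen peroxide, OO
Why: Cyclic hydroboration of a 2-vinylcycloalkene: borane first adds to the terminal C4, then the tethered B–H adds across C6=C20 with boron forced onto C20 (a five-membered borolane) and hydrogen onto C6. Delivery occurs from the face opposite the pseudo-axial C8 methyl, so oxidation with retention should give C6 and C20 in one step with C5 and O22 trans-diequatorial.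

Step 13
Reactants: 17 epoxy diol
Product: 18 triol (C4–OH, C11–OH, C20–OH)
Conditions: LiBHEt3 (5 equiv), THF, 0 °C to rt
Reagents that add atoms: none
Why: Hydride opens the oxirane by SN2 attack at C10, the carbon remote from the fully substituted C13; the C11–O bond is untouched, so the C11 configuration from step 8 is kept.

Step 14
Reactants: 18 triol
Product: 19 tris(triethylsilyl) ether of 18
Conditions: Et3SiOTf (4 equiv), 2,6-lutidine, CH2Cl2, −78 to 0 °C
Reagents that add atoms: triethylsilyl trifluoromethanesulfonate, CC[Si](CC)(CC)OS(=O)(=O)C(F)(F)F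
Why: Silyl triflate silylates primary, hindered secondary and tertiary hydroxyls alike; capping O22 first prevents ring closure of O22 onto C4 when C4 is activated.

Step 15
Reactants: 19 tris(triethylsilyl) ether of 18
Product: 20 primary alcohol (C4–OH; O12 and O22 as triethylsilyl ethers)
Conditions: pyridinium p-toluenesulfonate (10 mol %), MeOH/CH2Cl2, 0 °C
Reagents that add atoms: none
Why: Mild acid methanolysis cleaves the unhindered primary triethylsilyl ether much faster than the neopentyl-type secondary and the tertiary ones.

Step 16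
Reactants: 20 primary alcohol
Product: 21 primary iodide (C4–I)
Conditions: I2, PPh3, imidazole, CH2Cl2, 0 °C
Reagents that add atoms: iodine, II
Why: Appel-type iodination of a primary alcohol under buffered conditions that the hindered silyl ethers tolerate.

### CD half

Step 17
Reactants: 22 4,4-dimethylcyclohex-2-en-1-one
Product: 23 1,4,4-trimethylcyclohex-2-en-1-ol (racemic)
Conditions: MeLi, Et2O, −78 °C
Reagents that add atoms: methyllithium, [Li]C
Why: 1,2-Addition of methyllithium to an enone; the stereocentre is removed in the next step.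

Step 18
Reactants: 23 1,4,4-trimethylcyclohex-2-en-1-ol
Product: 24 3,6,6-trimethylcyclohex-2-en-1-one
Conditions: pyridinium chlorochromate, C5H5NH[CrO3Cl], CH2Cl2, rt
Reagents that add atoms: pyridinium chlorochromate, [O-][Cr](=O)(=O)Cl.c1cc[nH+]cc1
Why: Babler–Dauben oxidative transposition: the chromate ester of the tertiary allylic alcohol undergoes a [3,3] shift and is oxidised, moving the carbonyl next to the gem-dimethyl carbon (C23) and the methyl onto the β-carbon (C28).

Step 19
Reactants: 24 3,6,6-trimethylcyclohex-2-en-1-one
Product: 25 (1S,6S)-3,3,6-trimethyl-7-oxabicyclo[4.1.0]heptan-2-one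
Conditions: 9-amino-9-deoxy-epi-quinine·2 CF3CO2H (10 mol %), 50% aq. H2O2, dioxane, 35 °C
Reagents that add atoms: hydrogen peroxide, OO
Why: Amine-salt-catalysed asymmetric Weitz–Scheffer epoxidation of a cyclic enone through a chiral iminium ion; this sets the C28–O bond and with it all absolute configuration of the CD half.

Step 20
Reactants: 25 (1S,6S)-3,3,6-trimethyl-7-oxabicyclo[4.1.0]heptan-2-one
Product: 26 (S)-5-hydroxy-2,2,5-trimethylcyclohexan-1-one
Conditions: SmI2 (2.2 equiv), THF/MeOH, −90 °C
Reagents that add atoms: none
Why: Ketyl-mediated cleavage of the Cα–O bond (C24–O) of an α,β-epoxy ketone; the C28–O bond is not touched, and the cold neutral medium avoids retro-aldol and elimination.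

Step 21
Reactants: 26 (S)-5-hydroxy-2,2,5-trimethylcyclohexan-1-one
Product: 27 (S)-2,2,5-trimethyl-5-(triethylsilyloxy)cyclohexan-1-one
Conditions: Et3SiOTf, 2,6-lutidine, CH2Cl2, −78 °C
Reagents that add atoms: triethylsilyl trifluoromethanesulfonate, CC[Si](CC)(CC)OS(=O)(=O)C(F)(F)F
Why: Silylation of the tertiary alcohol blocks retro-aldol in the next, basic step and provides the bulky group that later directs C24.

Step 22
Reactants: 27 (S)-2,2,5-trimethyl-5-(triethylsilyloxy)cyclohexan-1-one
Product: 28 (S)-3,6,6-trimethyl-3-(triethylsilyloxy)cyclohex-1-en-1-yl trifluoromethanesulfonate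
Conditions: LiN(iPr)2, THF, −78 °C; Comins' reagent, −78 °C
Reagents that add atoms: N-(5-chloropyridin-2-yl)bis(trifluoromethanesulfonimide), O=S(=O)(N(c1ccc(Cl)cn1)S(=O)(=O)C(F)(F)F)C(F)(F)F
Why: Only C24 can be deprotonated; trapping the lithium enolate at −78 °C forestalls β-elimination of the silyloxy group.

Step 23
Reactants: 28 (S)-3,6,6-trimethyl-3-(triethylsilyloxy)cyclohex-1-en-1-yl trifluoromethanesulfonate
Product: 29 (S)-N-methoxy-N,3,6,6-tetramethyl-3-(triethylsilyloxy)cyclohex-1-ene-1-carboxamide
Conditions: Pd(OAc)2 (5 mol %), Ph2P(CH2)3PPh2, CO (1 atm), MeNH(OMe)·HCl, Et3N, DMF, 60 °C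
Reagents that add atoms: carbon monoxide, [C-]#[O+]; N,O-dimethylhydroxylamine hydrochloride, CNOC.Cl
Why: Palladium-catalysed aminocarbonylation of an enol triflate installs C3 as a Weinreb amide.

Step 24
Reactants: 29 (S)-N-methoxy-N,3,6,6-tetramethyl-3-(triethylsilyloxy)cyclohex-1-ene-1-carboxamide
Product: 30 1-[(S)-3,6,6-trimethyl-3-(triethylsilyloxy)cyclohex-1-en-1-yl]propan-1-one
Conditions: EtMgBr, THF, 0 °C
Reagents that add atoms: ethylmagnesium bromide, CC[Mg]Br
Why: Weinreb ketone synthesis brings in C2 and C1; the chelated tetrahedral intermediate prevents over-addition.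

Step 25
Reactants: 30 1-[(S)-3,6,6-trimethyl-3-(triethylsilyloxy)cyclohex-1-en-1-yl]propan-1-one
Product: 32 1-[(1R,2S,3S)-3,6,6-trimethyl-2-(prop-2-en-1-yl)-3-(triethylsilyloxy)cyclohexyl]propan-1-one, via trimethylsilyl enol ether 31 (not isolated)
Conditions: CH2=CHCH2MgBr, CuBr·SMe2 (1.2 equiv), LiCl, Me3SiCl, THF, −78 °C; then Bu4NF, AcOH, THF, −78 °C
Reagents that add atoms: allylmagnesium bromide, C=CC[Mg]Br
Why: Silyl-assisted conjugate addition of an allylcopper reagent to C24, anti to the pseudo-axial C28 silyloxy group of the γ-alkoxy enone, sets C24. Fluoride-triggered kinetic protonation of 31 at C23 from the face opposite the now axial allyl group should give the cis relation of C3 and C25.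

Step 26
Reactants: 32 1-[(1R,2S,3S)-3,6,6-trimethyl-2-(prop-2-en-1-yl)-3-(triethylsilyloxy)cyclohexyl]propan-1-one
Product: 33 2-[(1S,2R,6S)-3,3,6-trimethyl-2-propanoyl-6-(triethylsilyloxy)cyclohexyl]acetaldehyde
Conditions: O3, CH2Cl2, −78 °C; then PPh3
Reagents that add atoms: ozone, [O-][O+]=O
Why: Ozonolysis with reductive work-up turns the allyl group into the C25–C26 aldehyde; the alkene is the only ozone-sensitive group.

Step 27
Reactants: 33 2-[(1S,2R,6S)-3,3,6-trimethyl-2-propanoyl-6-(triethylsilyloxy)cyclohexyl]acetaldehyde
Product: 34 (4aS,5S,8aR)-2,5,8,8-tetramethyl-5-(triethylsilyloxy)-4a,5,6,7,8,8a-hexahydronaphthalen-1(4H)-one (cis-fused enone, C3=O, C2=C26)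
Conditions: (PhCH2)2NH2+ CF3CO2− (20 mol %), toluene, 50 °C
Reagents that add atoms: none
Why: Intramolecular aldol condensation: the less hindered enamine/enol at C2 attacks the C26 aldehyde (the only six-membered mode) and water is lost. The mild ammonium salt is chosen to avoid enolisation toward C23.

### Union and endgame

Step 28
Reactants: 21 primary iodide (C4–I); 34 (4aS,5S,8aR)-2,5,8,8-tetramethyl-5-(triethylsilyloxy)-4a,5,6,7,8,8a-hexahydronaphthalen-1(4H)-one
Product: 36 tertiary allylic alcohol with the C3–C4 bond (C3 epimers), via alkyllithium 35 (not isolated)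
Conditions: t-BuLi (2.1 equiv), Et2O/pentane, −78 °C; then 34, −78 to −40 °C
Reagents that add atoms: none
Why: Iodine–lithium exchange followed by 1,2-addition of the primary alkyllithium to the enone carbonyl C3; ether at −78 °C disfavours silyl migration and deprotonation at the hindered C23, and the new carbinol centre is removed in the next step.

Step 29
Reactants: 36 tertiary allylic alcohol with the C3–C4 bond
Product: 37 tris(triethylsilyl) ether of the target
Conditions: pyridinium chlorochromate, C5H5NH[CrO3Cl], NaOAc, CH2Cl2, rt
Reagents that add atoms: pyridinium chlorochromate, [O-][Cr](=O)(=O)Cl.c1cc[nH+]cc1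
Why: Babler–Dauben oxidative transposition moves oxygen from C3 to C26 and the alkene to C2=C3 without passing through an enolate at C23; all other hydroxyls are silylated.

Step 30
Reactants: 37 tris(triethylsilyl) ether of the target
Product: 38 target
Conditions: HF·pyridine, pyridine, THF, 0 °C to rt
Reagents that add atoms: none
Why: Buffered fluoride desilylation frees O12, O22 and O30 without base at the C23 γ-position and without strong acid at the tertiary carbinols.

## Compound list

1 | 2-methylcyclohex-2-en-1-one | CC1=CCCCC1=O | starting material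
2 | (R)-2-methylcyclohex-2-en-1-ol | O[C@@H]1CCCC=C1C | intermediate
3 | (1R,2R,6S)-1-methyl-7-oxabicyclo[4.1.0]heptan-2-ol | O[C@H]1[C@@]2(C)O[C@H]2CCC1 | intermediate
4 | (1S,6S)-1-methyl-7-oxabicyclo[4.1.0]heptan-2-one | O=C1[C@@]2(C)O[C@H]2CCC1 | intermediate
5 | allyl bromide | C=CCBr | starting material
6 | dilithium (S)-2-methyl-3-oxidocyclohex-1-en-1-olate | [Li]OC1=C(C)[C@@H](O[Li])CCC1 | intermediate
7 | (2R,3S)-3-hydroxy-2-methyl-2-(prop-2-en-1-yl)cyclohexan-1-one | C=CC[C@]1(C)[C@@H](O)CCCC1=O | intermediate
8 | 2-methylbut-3-en-2-ol | CC(C)(O)C=C | starting material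
9 | 2-methylbut-3-en-2-yl 2,2,2-trichloroacetimidate | CC(C)(C=C)OC(=N)C(Cl)(Cl)Cl | intermediate
10 | (2R,3S)-2-methyl-3-[(2-methylbut-3-en-2-yl)oxy]-2-(prop-2-en-1-yl)cyclohexan-1-one | C=CC[C@]1(C)[C@@H](OC(C)(C)C=C)CCCC1=O | intermediate
11 | (5aR,9aS)-2,2,5a-trimethyl-5,5a,7,8,9,9a-hexahydro-1-benzoxepin-6(2H)-one | C[C@@]12CC=CC(C)(C)O[C@H]1CCCC2=O | intermediate
12 | (3S,4S,5aR,9aS)-3,4-epoxy-2,2,5a-trimethyloctahydro-1-benzoxepin-6(2H)-one | C[C@@]12C[C@@H]3O[C@@H]3C(C)(C)O[C@H]1CCCC2=O | intermediate
13 | C20-methyl ketone of 12 (C20 epimers) | C[C@@]12C[C@@H]3O[C@@H]3C(C)(C)O[C@H]1CCC(C)C2=O | intermediate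
14 | C6 enol triflate of 13 | C[C@@]12C[C@@H]3O[C@@H]3C(C)(C)O[C@H]1CCC(C)=C2OS(=O)(=O)C(F)(F)F | intermediate
15 | C6-vinyl diene with the C10–C11 oxirane | C[C@@]12C[C@@H]3O[C@@H]3C(C)(C)O[C@H]1CCC(C)=C2C=C | intermediate
16 | trans-fused borolane (B on C4 and C20, B–H) | C[C@@]12C[C@@H]3O[C@@H]3C(C)(C)O[C@H]1CC[C@]1(C)[BH]CC[C@@H]21 | intermediate
17 | epoxy diol (C4–OH, C20–OH, C10–C11 oxirane) | C[C@@]12C[C@@H]3O[C@@H]3C(C)(C)O[C@H]1CC[C@](C)(O)[C@H]2CCO | intermediate
18 | triol (C4–OH, C11–OH, C20–OH) | C[C@@]12CC[C@H](O)C(C)(C)O[C@H]1CC[C@](C)(O)[C@H]2CCO | intermediate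
19 | tris(triethylsilyl) ether of 18 | C[C@@]12CC[C@H](O[Si](CC)(CC)CC)C(C)(C)O[C@H]1CC[C@](C)(O[Si](CC)(CC)CC)[C@H]2CCO[Si](CC)(CC)CC | intermediate
20 | primary alcohol (O12, O22 triethylsilyl) | C[C@@]12CC[C@H](O[Si](CC)(CC)CC)C(C)(C)O[C@H]1CC[C@](C)(O[Si](CC)(CC)CC)[C@H]2CCO | intermediate
21 | primary iodide (C4–I; O12, O22 triethylsilyl) | C[C@@]12CC[C@H](O[Si](CC)(CC)CC)C(C)(C)O[C@H]1CC[C@](C)(O[Si](CC)(CC)CC)[C@H]2CCI | intermediate
22 | 4,4-dimethylcyclohex-2-en-1-one | CC1(C)CCC(=O)C=C1 | starting material
23 | 1,4,4-trimethylcyclohex-2-en-1-ol (racemic) | CC1(O)CCC(C)(C)C=C1 | intermediate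
24 | 3,6,6-trimethylcyclohex-2-en-1-one | CC1=CC(=O)C(C)(C)CC1 | intermediate
25 | (1S,6S)-3,3,6-trimethyl-7-oxabicyclo[4.1.0]heptan-2-one | O=C1[C@H]2O[C@@]2(C)CCC1(C)C | intermediate
26 | (S)-5-hydroxy-2,2,5-trimethylcyclohexan-1-one | O=C1C[C@@](C)(O)CCC1(C)C | intermediate
27 | (S)-2,2,5-trimethyl-5-(triethylsilyloxy)cyclohexan-1-one | O=C1C[C@@](C)(O[Si](CC)(CC)CC)CCC1(C)C | intermediate
28 | (S)-3,6,6-trimethyl-3-(triethylsilyloxy)cyclohex-1-en-1-yl trifluoromethanesulfonate | FC(F)(F)S(=O)(=O)OC1=C[C@@](C)(O[Si](CC)(CC)CC)CCC1(C)C | intermediate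
29 | (S)-N-methoxy-N,3,6,6-tetramethyl-3-(triethylsilyloxy)cyclohex-1-ene-1-carboxamide | CON(C)C(=O)C1=C[C@@](C)(O[Si](CC)(CC)CC)CCC1(C)C | intermediate
30 | 1-[(S)-3,6,6-trimethyl-3-(triethylsilyloxy)cyclohex-1-en-1-yl]propan-1-one | CCC(=O)C1=C[C@@](C)(O[Si](CC)(CC)CC)CCC1(C)C | intermediate
31 | trimethylsilyl enol ether of 32 (C3=C23) | CCC(O[Si](C)(C)C)=C1[C@H](CC=C)[C@@](C)(O[Si](CC)(CC)CC)CCC1(C)C | intermediate
32 | 1-[(1R,2S,3S)-3,6,6-trimethyl-2-(prop-2-en-1-yl)-3-(triethylsilyloxy)cyclohexyl]propan-1-one | CCC(=O)[C@@H]1[C@H](CC=C)[C@@](C)(O[Si](CC)(CC)CC)CCC1(C)C | intermediate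
33 | 2-[(1S,2R,6S)-3,3,6-trimethyl-2-propanoyl-6-(triethylsilyloxy)cyclohexyl]acetaldehyde | CCC(=O)[C@@H]1[C@H](CC=O)[C@@](C)(O[Si](CC)(CC)CC)CCC1(C)C | intermediate
34 | (4aS,5S,8aR)-2,5,8,8-tetramethyl-5-(triethylsilyloxy)-4a,5,6,7,8,8a-hexahydronaphthalen-1(4H)-one | O=C1C(C)=CC[C@H]2[C@@H]1C(C)(C)CC[C@]2(C)O[Si](CC)(CC)CC | intermediate
35 | alkyllithium from 21 (C4–Li) | C[C@@]12CC[C@H](O[Si](CC)(CC)CC)C(C)(C)O[C@H]1CC[C@](C)(O[Si](CC)(CC)CC)[C@H]2CC[Li] | intermediate
36 | tertiary allylic alcohol with the C3–C4 bond (C3 epimers) | C[C@@]12CC[C@H](O[Si](CC)(CC)CC)C(C)(C)O[C@H]1CC[C@](C)(O[Si](CC)(CC)CC)[C@H]2CCC1(O)C(C)=CC[C@H]2[C@@H]1C(C)(C)CC[C@]2(C)O[Si](CC)(CC)CC | intermediate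
37 | tris(triethylsilyl) ether of the target | C[C@@]12CC[C@H](O[Si](CC)(CC)CC)C(C)(C)O[C@H]1CC[C@](C)(O[Si](CC)(CC)CC)[C@H]2CCC1=C(C)C(=O)C[C@H]2[C@@H]1C(C)(C)CC[C@]2(C)O[Si](CC)(CC)CC | intermediate
38 | target | C[C@@]12CC[C@H](O)C(C)(C)O[C@H]1CC[C@](C)(O)[C@H]2CCC1=C(C)C(=O)C[C@H]2[C@@H]1C(C)(C)CC[C@]2(C)O | target

## Step count and least certain steps

Total: 30 steps. Longest linear sequence: 18 steps (steps 1–4, 6–16 and 28–30, from compound 1). The CD half takes 11 steps (17–27) and the imidate one step (5).

**Step 7 (key step).** Intermolecular metathesis may outrun closure onto the hindered 1,1-dimethylallyl alkene, or a ruthenium hydride may move the allyl double bond and lead to a contracted ring. Fallback by relay ring-closing metathesis, from 7 back to 11: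
- The dianion of 2-methylbut-3-yn-2-ol is alkylated with 5-bromopent-1-ene to 2-methylnon-8-en-3-yn-2-ol F1.
- LiAlH4 reduces the propargylic alcohol to (E)-2-methylnona-3,8-dien-2-ol F2.
- Cl3CCN/DBU gives the trichloroacetimidate F3.
- Acid-catalysed etherification of 7 as in step 6 gives the relay ether F4.
- With the same ruthenium catalyst the carbene loads on the unhindered terminal alkene of the relay arm, expels cyclopentene, arrives on C11 and closes onto the allyl group to give 11.

**Step 4.** The enolate may be protonated by ammonia before it is alkylated, the alkoxide may be O-allylated, or the product alkoxide may undergo retro-aldol cleavage. Fallback from 4 back to 7: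
- Li/NH3 cleavage as before, then quench with Me3SiCl/Et3N, gives the bis(trimethylsilyl) derivative F5.
- Tsuji allylation of the silyl enol ether (Pd2(dba)3, Ph2PCH2CH2PPh2, allyl methyl carbonate, THF) under neutral conditions, again anti to the C17 oxygen, gives the silyl ether F6.
- Methanolysis with citric acid in MeOH gives 7.

**Step 8.** Facial discrimination by the C8 methyl may be insufficient on the flexible seven-membered ring. Fallback from 11 to 12 with reagent control: epoxidation with a chiral dioxirane generated from a fructose-derived ketone of the type used for cis-alkenes and KHSO5 at buffered pH, in place of substrate control; no new compound is involved.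

**Step 12.** The tethered B–H may fail to add to the tetrasubstituted C6=C20 bond (stalling at the monoalkylborane), or the borane may attack the oxirane. Fallback from 12 to 19, avoiding the tetrasubstituted alkene:
- Triflation of 12 (KN(SiMe3)2, PhNTf2) gives enol triflate F7.
- Vinylation as in step 11 gives diene F8.
- Cyclic hydroboration–oxidation of this trisubstituted 2-vinylcyclohexene (the well-established case) gives diol F9 with a secondary C20–OH.
- Et3SiCl/imidazole silylates the primary hydroxyl to give F10.
- Dess–Martin oxidation gives ketone F11, in which C6 can equilibrate to the equatorial side chain.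
- Wittig methylenation (Ph3P=CH2) gives F12.
- mCPBA epoxidises the exocyclic alkene from the face opposite C8 (the monosubstituted-free substrate has no competing alkene) to give bis-epoxide F13.
- LiBHEt3 opens both oxiranes, at C10 and at the C21 methylene, to give diol F14.
- Et3SiOTf gives 19.

**Step 19.** Iminium formation at a carbonyl flanked by the quaternary C33 may be slow, leaving room for uncatalysed, racemic epoxidation. Fallback from 24 to 25 by a hydroxyl relay, as in steps 1–3:
- CBS reduction of 24 with the catalyst enantiomer that gives (S)-3,6,6-trimethylcyclohex-2-en-1-ol F15.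
- VO(acac)2/t-BuOOH gives the cis-epoxy alcohol F16.
- Dess–Martin oxidation gives 25.

**Step 25.** The twisted, hindered enone may react by 1,2-addition or not at all, the silyloxy group may give too little facial bias, or C23 may equilibrate after protonation. Fallback from 28 to 32 through a more reactive acceptor:
- Palladium-catalysed formylation of 28 (Pd(PPh3)4, CO, Bu3SnH) gives enal F17.
- Allylcopper addition and cold kinetic protonation as in step 25 give aldehyde F18.
- EtMgBr gives alcohol F19.
- Dess–Martin oxidation gives 32.

## Further compounds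

F1 | step 7 | 2-methylnon-8-en-3-yn-2-ol | CC(C)(O)C#CCCCC=C
F2 | step 7 | (E)-2-methylnona-3,8-dien-2-ol | CC(C)(O)/C=C/CCCC=C
F3 | step 7 | (E)-2-methylnona-3,8-dien-2-yl 2,2,2-trichloroacetimidate | CC(C)(/C=C/CCCC=C)OC(=N)C(Cl)(Cl)Cl
F4 | step 7 | (2R,3S)-2-methyl-3-{[(E)-2-methylnona-3,8-dien-2-yl]oxy}-2-(prop-2-en-1-yl)cyclohexan-1-one | C=CC[C@]1(C)[C@@H](OC(C)(C)/C=C/CCCC=C)CCCC1=O
F5 | step 4 | (S)-2-methyl-1,3-bis(trimethylsilyloxy)cyclohex-1-ene | C[Si](C)(C)OC1=C(C)[C@@H](O[Si](C)(C)C)CCC1
F6 | step 4 | (2R,3S)-2-methyl-2-(prop-2-en-1-yl)-3-(trimethylsilyloxy)cyclohexan-1-one | C=CC[C@]1(C)[C@@H](O[Si](C)(C)C)CCCC1=O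
F0 | step 8 | none | none
F7 | step 12 | C6 enol triflate of 12 | C[C@@]12C[C@@H]3O[C@@H]3C(C)(C)O[C@H]1CCC=C2OS(=O)(=O)C(F)(F)F
F8 | step 12 | C6-vinyl diene without the C20 methyl | C[C@@]12C[C@@H]3O[C@@H]3C(C)(C)O[C@H]1CCC=C2C=C
F9 | step 12 | epoxy diol with secondary C20–OH | C[C@@]12C[C@@H]3O[C@@H]3C(C)(C)O[C@H]1CC[C@H](O)[C@H]2CCO
F10 | step 12 | C4 triethylsilyl ether of F9 | C[C@@]12C[C@@H]3O[C@@H]3C(C)(C)O[C@H]1CC[C@H](O)[C@H]2CCO[Si](CC)(CC)CC
F11 | step 12 | C20 ketone | C[C@@]12C[C@@H]3O[C@@H]3C(C)(C)O[C@H]1CCC(=O)[C@H]2CCO[Si](CC)(CC)CC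
F12 | step 12 | C20 exocyclic methylene compound | C[C@@]12C[C@@H]3O[C@@H]3C(C)(C)O[C@H]1CCC(=C)[C@H]2CCO[Si](CC)(CC)CC
F13 | step 12 | bis-epoxide (C10–C11 and C20 spiro-oxirane, both oxygens anti to C8) | C[C@@]12C[C@@H]3O[C@@H]3C(C)(C)O[C@H]1CC[C@@]4(CO4)[C@H]2CCO[Si](CC)(CC)CC
F14 | step 12 | C11,C20-diol with C4 triethylsilyl ether | C[C@@]12CC[C@H](O)C(C)(C)O[C@H]1CC[C@](C)(O)[C@H]2CCO[Si](CC)(CC)CC
F15 | step 19 | (S)-3,6,6-trimethylcyclohex-2-en-1-ol | CC1=C[C@H](O)C(C)(C)CC1
F16 | step 19 | (1R,2R,6S)-3,3,6-trimethyl-7-oxabicyclo[4.1.0]heptan-2-ol | O[C@H]1[C@H]2O[C@@]2(C)CCC1(C)C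
F17 | step 25 | (S)-3,6,6-trimethyl-3-(triethylsilyloxy)cyclohex-1-ene-1-carbaldehyde | O=CC1=C[C@@](C)(O[Si](CC)(CC)CC)CCC1(C)C
F18 | step 25 | (1R,2S,3S)-3,6,6-trimethyl-2-(prop-2-en-1-yl)-3-(triethylsilyloxy)cyclohexane-1-carbaldehyde | O=C[C@@H]1[C@H](CC=C)[C@@](C)(O[Si](CC)(CC)CC)CCC1(C)C
F19 | step 25 | 1-[(1R,2S,3S)-3,6,6-trimethyl-2-(prop-2-en-1-yl)-3-(triethylsilyloxy)cyclohexyl]propan-1-ol | CCC(O)[C@@H]1[C@H](CC=C)[C@@](C)(O[Si](CC)(CC)CC)CCC1(C)C
A1 | alternative 1 | 5-(2,4-dimethoxy-3-methylphenyl)-5-methylhexan-2-one | COc1ccc(C(C)(C)CCC(C)=O)c(OC)c1C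
A2 | alternative 1 | bicyclic dienol with enol ethers at C3 and C26 | C[C@H]1C(OC)=C2[C@H](C=C1OC)[C@@](C)(O)CCC2(C)C
A3 | alternative 2 | 8-(tert-butyldimethylsilyloxy)-6,6,9-trimethyldeca-1,7,9-trien-3-one | C=C(C)C(O[Si](C)(C)C(C)(C)C)=CC(C)(C)CCC(=O)C=C
A4 | alternative 2 | cis-fused bicyclic ketone with the silyl enol ether at C3 | CC1=C(O[Si](C)(C)C(C)(C)C)[C@@H]2[C@H](CC1)C(=O)CCC2(C)C
A5 | alternative 3 | oxepane with the C20 methyl ketone chain on C17 and the enoate on C7 | CC(=O)CC[C@@H]1OC(C)(C)[C@@H](O[Si](C)(C)C(C)(C)C)CC[C@@]1(C)/C=C/C(=O)OC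
A6 | alternative 3 | rings A and B with the γ-lactone between O22 and C4 | O=C1C[C@H]2[C@]3(C)CC[C@H](O[Si](C)(C)C(C)(C)C)C(C)(C)O[C@H]3CC[C@]2(C)O1
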